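## Analysis of the target

- The target (26) is tricyclic. A cyclohexane (ring A) is cis-fused to a cyclopentanone (ring B), and a nine-membered N-formyl azonane (ring C) is attached to ring B through the quaternary fusion carbon and the carbon next to it.
- Hydrindane numbering is used throughout: C1 (alkylidene carbon), C2 (ketone), C3, C3a (fusion CH), C4, C5 (methyl, tertiary acetate), C6, C7 (secondary acetate), C7a (quaternary); C1'–C3' run from C1 to nitrogen and C1''–C3'' from C7a to nitrogen.
- There are four stereocentres, C3a, C5, C7 and C7a, all S. The C7 oxygen lies on the face of ring A that carries the C7a–C1 bond, the C3a hydrogen is cis to the C1'' chain (cis fusion), and the C5 acetate is cis-1,3 to the C7 acetate.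
- The C1=C1' double bond is exocyclic to ring B, conjugated with the C2 ketone and E, which is the cis arrangement inside ring C.
- Sensitive groups are the tertiary acetate (ionises in strong acid), the secondary acetate and the formamide (hydride, strong base), and the enone (adds thiols and amines). In any intermediate that has a carbonyl at C1, a free C7 hydroxyl would be a β-hydroxy ketone open to retro-aldol cleavage.
- The difficulty lies in the quaternary stereocentre shared by all three rings and flanked by two further stereocentres, in the medium ring, and in an enone whose carbonyl sits one carbon further from C7a than carbonyl-based bond formation would place it.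
- The route rests on ring A: oxygen at C7 next to C7a and methyl at C5 opposite to it, with the C5–C6 positions free to carry a double bond. This is the ortho/para pattern that a 1-silyloxy-3-methylbutadiene leaves on a 2-substituted cyclopentenone.

## Retrosynthetic reasoning

**Enone to cyclopentene (26 ⇒ 25 ⇒ 24 ⇒ 23).** No skeletal bond is cut. The C2 ketone and the C1=C1' alkene are traced back through allylic alcohol 25 and epoxide 24 to the C1=C2 cyclopentene 23. This 1,2-transposition is the price of a cycloaddition that leaves its carbonyl at C1. It is regiochemically safe because C7a is quaternary, so a C1–O bond that opens can only lose hydrogen from C1'. Because C1' already lies in ring C, the new double bond should take the cis-in-ring (E-enone) geometry.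

**Ring C (23 ⇒ 22 ⇒ 21 ⇒ 20).** The azonane is cut at the N–C3'' bond, the only heteroatom bond in the ring. The forward reaction is alkylation of an acidic nosyl amide by a primary carbinol carbon, a closure that tolerates medium rings when the two arms sit on adjacent carbons. It is placed before the enone exists, so that nosyl removal by thiolate meets no Michael acceptor and the alkene geometry is left to the ring.

**Side-arm adjustment (20 ⇒ 18 ⇒ 16).** The hydroxypropyl arm on C7a comes from the allyl group by anti-Markovnikov hydration, and the nosyl amide from the Boc carbamate. Both acetates are already in place at 16, so no hydroxyl other than the primary one can compete in the ring closure.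

**Ring-A oxygenation (16 ⇒ 15 ⇒ 14 ⇒ 13 ⇒ 12).** The tertiary C5–O bond is disconnected to the C5=C6 alkene. The C7 hydroxyl of 13 directs epoxidation to its own face, and hydride opens epoxide 14 at the secondary C6, which leaves the C5 oxygen cis to the C7 oxygen. These steps must come after the C1 carbonyl has gone (hydride, retro-aldol) and before acetates, nosyl group or formamide are present.

**C1–C1' bond (12 ⇒ 9 + 10, through 11; 9 ⇒ 7).** The aminopropyl arm is cut from C1 as a B-alkyl cross-coupling between enol triflate 9 and the borane 11 made from carbamate 10. Ketone 7 can enolise only towards C2, so the triflate forms at one position only, and the coupling leaves the C1=C2 alkene needed for the later transposition.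

**Ring A (7 ⇒ 4 + 6).** The C7–C7a and C3a–C4 bonds are cut together. The cut is made here because one cycloaddition then delivers the quaternary centre, the adjacent oxygenated centre, the cis fusion and the C5=C6 alkene. The forward step has to control regiochemistry, endo geometry and the enantiotopic face of enone 4.

**Building blocks (4 ⇒ 2 + 3, 2 ⇒ 1; 6 ⇒ 5).** The dienophile comes from enone 1 by α-iodination and allyl transfer from stannane 3. The diene is the silyl dienol ether of enal 5. The material before the key step is therefore made in three simple steps.

## Alternatives that were turned down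

**Alternative 1:** The saturated N–CH2–CH2 unit of ring C is traced back to a cis enamide, cyclic compound A1, and A1 is cut at its C2''=C3'' double bond to the N-vinylformamide diene A2. The forward key step is ring-closing metathesis of A2 with second-generation Hoveyda–Grubbs catalyst.
- In its favour: the allyl group on C7a is used as it stands, a cis alkene is the natural outcome in a nine-membered ring, and no sulfonamide has to be put on and taken off. On step economy for ring C it is stronger than the chosen route.
- Against it: it does not address the stereochemically dense bicyclic core, which still needs its own asymmetric construction. N-vinyl amides give stabilised ruthenium carbenes that turn over slowly, and medium-ring closure competes with oligomerisation. A2 must already carry the exocyclic enone with its geometry set without help from the ring. A1 is one oxidation level too high, so the enamide double bond would have to be hydrogenated in the presence of the conjugated C1=C1' bond.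
- The chosen route closes ring C at the final oxidation level and lets the ring set the enone geometry afterwards.

**Alternative 2:** Ring B is opened at the bond between C3a and C3, leading from enedione A3 back to the prochiral triketone A4 (allyl cis to methyl). The forward key step is an amino-acid-catalysed intramolecular aldol condensation that selects one of two enantiotopic ring carbonyls.
- In its favour: it is metal-free and cheap, it sets C7a, and it puts the ring-B carbonyl at C2 where the target has it. No transposition is needed, which is a real advantage over the chosen route.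
- Against it: the well-developed amino-acid aldol cyclisations close six-membered enones, whereas here a cyclopentenone must be closed from a 2-oxopropyl arm, with uncertain enantiocontrol. A4 has a cis/trans relationship at C5 that must be prepared cleanly. A3 carries C5 as CH(CH3), so the tertiary C5–O bond would need a C–H oxidation or a desaturation–hydration sequence. The cis fusion, the C7 carbinol and the alkylidene at the hindered C1 methylene (in competition with C3) would each need a separate selective step.
- The cycloaddition fixes three stereocentres at once and leaves the C5=C6 alkene exactly where the tertiary alcohol is needed.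

**Alternative 3:** Rings A and B are disconnected together at C3a–C7a and at both bonds to C2, leading from bicyclic enone A5 back to the acyclic 1,7-enyne A6, which already holds both oxygenated stereocentres. The forward key step is a Pauson–Khand reaction mediated by Co2(CO)8.
- In its favour: three C–C bonds and two rings form in one step, the carbonyl arrives at C2, C1 is the only saturated α-position of A5, and the oxygen stereocentres come from reliable acyclic chemistry. In bonds formed per step and in carbonyl placement it is stronger than the chosen route.
- Against it: 1,7-enynes cyclise less readily than 1,6-enynes, and a 1,1-disubstituted alkene that must become a quaternary centre lowers reactivity further. The quaternary centre is induced only by the neighbouring C7 silyloxy group. The C3=C3a bond of A5 must later be reduced with cis selectivity. A6 needs a long linear synthesis that includes a tertiary carbinol stereocentre, and the cobalt is stoichiometric.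
- The chosen route reaches the bicyclic core in four steps from commodity chemicals under catalytic asymmetric control and sets the fusion hydrogen in the ring-forming step.

Key step: step 4

Assumption: the oxazaborolidinium derived from α,α-diphenylprolinol is used as the enantiomer that delivers the (3aR,7S,7aR) adduct.

## Route

Step 1
Reactants: 1 cyclopent-2-en-1-one
Product: 2 2-iodocyclopent-2-en-1-one
Conditions: I2, K2CO3, DMAP (cat.), THF–H2O, rt
Reagents that add atoms: iodine, II
Why: Baylis–Hillman-type α-iodination of an enone: DMAP adds in conjugate fashion, the enolate is iodinated and the amine is eliminated, a standard reaction of cyclic enones.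

Step 2
Reactants: 2 2-iodocyclopent-2-en-1-one; 3 allyltributylstannane
Product: 4 2-allylcyclopent-2-en-1-one
Conditions: Pd(PPh3)4 (5 mol%), CuI (10 mol%), DMF, 50 °C
Reagents that add atoms: none
Why: Stille coupling of an α-iodoenone with an allylstannane; oxidative addition of zerovalent palladium to the electron-poor C–I bond is fast, CuI speeds transmetalation, and the mild temperature should limit migration of the allyl double bond into conjugation.

Step 3
Reactants: 5 3-methylbut-2-enal
Product: 6 (E)-1-(tert-butyldimethylsilyloxy)-3-methylbuta-1,3-diene
Conditions: TBSOTf, Et3N, Et2O, 0 °C → rt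
Reagents that add atoms: tert-butyldimethylsilyl trifluoromethanesulfonate, CC(C)(C)[Si](C)(C)OS(=O)(=O)C(F)(F)F
Why: Vinylogous silyl enol ether formation: O-silylation of the enal and γ-deprotonation at a methyl group should give the conjugated dienol ether, the E isomer being favoured from the s-trans oxocarbenium ion.

Step 4
Reactants: 4 2-allylcyclopent-2-en-1-one; 6 (E)-1-(tert-butyldimethylsilyloxy)-3-methylbuta-1,3-diene
Product: 7 (3aR,7S,7aR)-7a-allyl-7-(tert-butyldimethylsilyloxy)-5-methyl-2,3,3a,4,7,7a-hexahydro-1H-inden-1-one
Conditions: B-(o-tolyl)oxazaborolidine from α,α-diphenylprolinol (20 mol%; the antipode that gives 7), AlBr3 (16 mol%), 6 (2 equiv), CH2Cl2, −78 → −20 °C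
Reagents that add atoms: none
Why: A Lewis-acid-catalysed normal-demand Diels–Alder reaction, the closest known type being the chiral oxazaborolidinium-catalysed cycloaddition of cyclic enones with oxygenated dienes. The cationic boron binds the carbonyl of 4 and lowers its LUMO, and bond formation is concerted but asynchronous: the unsubstituted terminus of 6 bonds first to the β-carbon of the enone (future C3a–C4 bond), the silyloxy-bearing terminus then to the α-carbon (future C7–C7a bond). Ring A is closed in this one intermolecular [4+2] event, suprafacial on both partners. Regiochemistry needs no help beyond the diene itself, since the 1-silyloxy and 3-methyl groups raise the HOMO coefficient at the same terminus (ortho/para orientation). The relative configuration of C7 and C7a follows from the endo transition state, in which the carbonyl lies under the diene and the E-configured silyloxy group ends cis to the C7a–C1 bond and trans to the allyl group. C3a is fixed by suprafacial addition to the ring double bond, which can only give the cis ring fusion. The absolute configuration is set by the catalyst, which blocks one face of the bound enone. What the step needs is enough activation of a hindered α-substituted enone without destroying the acid-labile dienol ether, which is why the aprotic AlBr3-activated catalyst, low temperature and an excess of 6 are specified.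

Step 5
Reactants: 7 cycloadduct ketone
Product: 9 7a-allyl-7-(tert-butyldimethylsilyloxy)-5-methyl-3a,4,7,7a-tetrahydro-3H-inden-1-yl trifluoromethanesulfonate (stereocentres as in 7), via potassium enolate 8 (not isolated)
Conditions: KN(SiMe3)2, THF, −78 °C; PhNTf2, −78 → 0 °C
Reagents that add atoms: N-phenylbis(trifluoromethanesulfonimide), O=S(=O)(N(c1ccccc1)S(=O)(=O)C(F)(F)F)C(F)(F)F
Why: Enolate O-triflation; C7a is quaternary, so the ketone can be deprotonated only at C2, and the β-silyloxy group cannot be eliminated because C7a carries no hydrogen.

Step 6
Reactants: 9 enol triflate; 10 tert-butyl allylcarbamate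
Product: 12 tert-butyl {3-[7a-allyl-7-(tert-butyldimethylsilyloxy)-5-methyl-3a,4,7,7a-tetrahydro-3H-inden-1-yl]propyl}carbamate (stereocentres as in 7), via alkylborane 11 (not isolated)
Conditions: 10 (1.6 equiv), 9-BBN (1.5 equiv), THF, 0 °C → rt; then 9, Pd(dppf)Cl2 (5 mol%), AsPh3, Cs2CO3, DMF–H2O, rt
Reagents that add atoms: none
Why: Hydroboration of the terminal alkene of 10 followed by B-alkyl Suzuki–Miyaura coupling with the alkenyl triflate; 10 is kept in excess over the borane so that no B–H is left to attack the allyl group of 9, and transmetalation at room temperature should outrun any Heck-type reaction of the alkenylpalladium intermediate.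

Step 7
Reactants: 12 silyl ether carbamate
Product: 13 tert-butyl [3-(7a-allyl-7-hydroxy-5-methyl-3a,4,7,7a-tetrahydro-3H-inden-1-yl)propyl]carbamate (stereocentres as in 7)
Conditions: Bu4NF, THF, 0 °C → rt
Reagents that add atoms: none
Why: Fluoride-mediated desilylation; with the C1 carbonyl gone, the alkoxide set free can no longer fragment by retro-aldol cleavage.

Step 8
Reactants: 13 allylic alcohol
Product: 14 5,6-epoxide of 13 with the epoxide oxygen cis to the C7 hydroxyl
Conditions: VO(acac)2 (5 mol%), t-BuOOH (1.1 equiv), CH2Cl2, 0 °C
Reagents that add atoms: tert-butyl hydroperoxide, CC(C)(C)OO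
Why: Hydroxyl-directed vanadium-catalysed epoxidation of an allylic alcohol; the vanadate ester of the C7 hydroxyl delivers oxygen to the syn face of C5=C6, which sets C5 and C6, and an allylic alkene should react much faster than the homoallylic C1=C2 bond or the terminal alkene.

Step 9
Reactants: 14 epoxy alcohol
Product: 15 tert-butyl [3-(7a-allyl-5,7-dihydroxy-5-methyl-3a,4,5,6,7,7a-hexahydro-3H-inden-1-yl)propyl]carbamate with the 5-OH and 7-OH cis
Conditions: LiAlH4, THF, 0 °C → rt; aq. NaOH work-up
Reagents that add atoms: none
Why: SN2 hydride opening of a trisubstituted epoxide at its less substituted carbon C6; the C5–O bond is not touched, so the tertiary hydroxyl stays cis to the C7 hydroxyl, and the N–H carbamate is deprotonated and should resist hydride at or below room temperature.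

Step 10
Reactants: 15 cis-diol
Product: 16 5,7-diacetate of 15
Conditions: Ac2O, Et3N, DMAP, CH2Cl2, rt
Reagents that add atoms: acetic anhydride, CC(=O)OC(C)=O
Why: DMAP-catalysed (Steglich-type) acylation; the acetylpyridinium ion acylates the secondary and, more slowly, the tertiary alcohol at room temperature, conditions under which a carbamate N–H is not expected to be acylated.

Step 11
Reactants: 16 diacetate
Product: 18 7a-(3-hydroxypropyl) analogue of 16, via alkylborane 17 (not isolated)
Conditions: 9-BBN, THF, 0 °C → rt; then NaBO3·4H2O, THF–H2O, rt
Reagents that add atoms: sodium perborate, [Na+].[Na+].O[B-]1(O)OO[B-](O)(O)OO1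
Why: Anti-Markovnikov hydroboration–oxidation; 9-BBN should take the monosubstituted alkene and leave the hindered trisubstituted C1=C2 bond, the esters and the carbamate, and perborate oxidises the C–B bond without the strong base that would cleave acetates.

Step 12
Reactants: 18 primary alcohol carbamate
Product: 20 N-[3-(indenyl)propyl]-2-nitrobenzenesulfonamide bearing the 5,7-diacetate and the 7a-(3-hydroxypropyl) arm, via amino alcohol 19 (not isolated)
Conditions: TMSOTf, 2,6-lutidine, CH2Cl2, 0 °C; MeOH, evaporate; then 2-nitrobenzenesulfonyl chloride, Et3N, CH2Cl2, 0 °C
Reagents that add atoms: 2-nitrobenzenesulfonyl chloride, O=[N+]([O-])c1ccccc1S(=O)(=O)Cl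
Why: Silyl triflate-mediated cleavage of the Boc carbamate through its silyl carbamate, which loses CO2 on methanolysis, followed by N-sulfonylation; the buffered aprotic conditions are chosen to spare the tertiary acetate, and the amine should be sulfonylated far faster than the primary alcohol.

Step 13
Reactants: 20 nosyl amide alcohol
Product: 21 N-(2-nitrophenylsulfonyl) azonane: tricycle with ring C closed between N and C3'' and a C1=C2 double bond in ring B and the 5,7-diacetate
Conditions: PPh3, DIAD, toluene–THF (0.002 M, slow addition of 20), rt
Reagents that add atoms: none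
Why: Intramolecular Fukuyama–Mitsunobu N-alkylation; the acidic nosyl amide is deprotonated by the phosphonium betaine and displaces the activated primary oxygen, the two arms on adjacent carbons and high dilution favour the nine-membered ring over oligomers, and the acetylated C7 oxygen cannot compete as a nucleophile.

Step 14
Reactants: 21 N-nosyl azonane
Product: 22 free secondary azonane amine
Conditions: PhSH, K2CO3, DMF, rt
Reagents that add atoms: none
Why: Fukuyama nosyl cleavage: thiolate adds at the sulfonyl-bearing carbon of the nitroarene (Meisenheimer complex), SO2 is lost and the amine is released under conditions that leave acetates and the isolated alkene alone; it is done here because thiolate would add to the later enone.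

Step 15
Reactants: 22 azonane amine
Product: 23 N-formyl azonane with the C1=C2 double bond
Conditions: HCO2CH2CF3, THF, 50 °C
Reagents that add atoms: 2,2,2-trifluoroethyl formate, O=COCC(F)(F)F
Why: N-formylation of a secondary amine by acyl transfer from an activated formate ester; no free hydroxyl is present to compete.

Step 16
Reactants: 23 N-formyl cyclopentene
Product: 24 C1–C2 epoxide of 23 (either face)
Conditions: mCPBA, NaHCO3, CH2Cl2, 0 °C → rt
Reagents that add atoms: 3-chloroperbenzoic acid, O=C(OO)c1cccc(Cl)c1
Why: Prilezhaev epoxidation of the only alkene left; the configuration of the epoxide does not matter because C1 and C2 both lose their stereochemistry in steps 17 and 18.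

Step 17
Reactants: 24 epoxide
Product: 25 allylic alcohol with the C2 hydroxyl and the exocyclic (E)-C1=C1' double bond
Conditions: Cp2TiCl2 (2.5 equiv), Mn dust, THF, rt; then 24, rt
Reagents that add atoms: none
Why: Titanocene-mediated isomerisation of an epoxide to an allylic alcohol (Nugent–RajanBabu opening followed by β-hydrogen loss); trivalent titanium opens the epoxide homolytically to the tertiary C1 radical, which can lose hydrogen only from C1' because C7a is quaternary and C2 carries the titanium alkoxide. Ring C should force the cis-in-ring alkene; esters and the formamide are tolerated.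

Step 18
Reactants: 25 allylic alcohol
Product: 26 target, (3aS,5S,7S,7aS)-5,7-diacetoxy-5-methylhydrindan-2-one whose C1 is the (E)-alkylidene carbon of the N-formyl azonane closed through C7a
Conditions: Dess–Martin periodinane, NaHCO3, CH2Cl2, 0 °C → rt
Reagents that add atoms: none
Why: Dess–Martin oxidation of a secondary allylic alcohol to the conjugated enone under buffered conditions; no stereocentre is made or disturbed and the alkene geometry is kept.

## Compound list

1 | cyclopent-2-en-1-one | O=C1CCC=C1 | starting material
2 | 2-iodocyclopent-2-en-1-one | O=C1CCC=C1I | intermediate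
3 | allyltributylstannane | C=CC[Sn](CCCC)(CCCC)CCCC | starting material
4 | 2-allylcyclopent-2-en-1-one | O=C1CCC=C1CC=C | intermediate
5 | 3-methylbut-2-enal | CC(C)=CC=O | starting material
6 | (E)-1-(tert-butyldimethylsilyloxy)-3-methylbuta-1,3-diene | C=C(C)/C=C/O[Si](C)(C)C(C)(C)C | intermediate
7 | (3aR,7S,7aR)-7a-allyl-7-(tert-butyldimethylsilyloxy)-5-methyl-2,3,3a,4,7,7a-hexahydro-1H-inden-1-one | CC(C)(C)[Si](C)(C)O[C@H]1C=C(C)C[C@H]2CCC(=O)[C@]21CC=C | intermediate
8 | potassium C1=C2 enolate of 7 (formed in the flask) | CC(C)(C)[Si](C)(C)O[C@H]1C=C(C)C[C@H]2CC=C([O-])[C@]21CC=C.[K+] | intermediate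
9 | 7a-allyl-7-(tert-butyldimethylsilyloxy)-5-methyl-3a,4,7,7a-tetrahydro-3H-inden-1-yl trifluoromethanesulfonate, stereocentres as in 7 | CC(C)(C)[Si](C)(C)O[C@H]1C=C(C)C[C@H]2CC=C(OS(=O)(=O)C(F)(F)F)[C@]21CC=C | intermediate
10 | tert-butyl allylcarbamate | C=CCNC(=O)OC(C)(C)C | starting material
11 | tert-butyl [3-(9-borabicyclo[3.3.1]nonan-9-yl)propyl]carbamate (formed in the flask) | CC(C)(C)OC(=O)NCCCB1C2CCCC1CCC2 | intermediate
12 | tert-butyl {3-[7a-allyl-7-(tert-butyldimethylsilyloxy)-5-methyl-3a,4,7,7a-tetrahydro-3H-inden-1-yl]propyl}carbamate, stereocentres as in 7 | CC(C)(C)[Si](C)(C)O[C@H]1C=C(C)C[C@H]2CC=C(CCCNC(=O)OC(C)(C)C)[C@]21CC=C | intermediate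
13 | tert-butyl [3-(7a-allyl-7-hydroxy-5-methyl-3a,4,7,7a-tetrahydro-3H-inden-1-yl)propyl]carbamate, stereocentres as in 7 | O[C@H]1C=C(C)C[C@H]2CC=C(CCCNC(=O)OC(C)(C)C)[C@]21CC=C | intermediate
14 | 5,6-epoxide of 13, epoxide oxygen cis to the C7 hydroxyl | O[C@H]1[C@H]3O[C@@]3(C)C[C@H]2CC=C(CCCNC(=O)OC(C)(C)C)[C@]21CC=C | intermediate
15 | tert-butyl [3-(7a-allyl-5,7-dihydroxy-5-methyl-3a,4,5,6,7,7a-hexahydro-3H-inden-1-yl)propyl]carbamate, 5-OH and 7-OH cis and on the face of the C7a–C1 bond, cis fusion | O[C@H]1C[C@@](C)(O)C[C@H]2CC=C(CCCNC(=O)OC(C)(C)C)[C@]21CC=C | intermediate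
16 | 5,7-diacetate of 15 | CC(=O)O[C@H]1C[C@@](C)(OC(C)=O)C[C@H]2CC=C(CCCNC(=O)OC(C)(C)C)[C@]21CC=C | intermediate
17 | 9-BBN adduct of 16 at the terminal carbon of the former allyl group (formed in the flask) | CC(=O)O[C@H]1C[C@@](C)(OC(C)=O)C[C@H]2CC=C(CCCNC(=O)OC(C)(C)C)[C@]21CCCB3C4CCCC3CCC4 | intermediate
18 | 7a-(3-hydroxypropyl) diacetate carbamate | CC(=O)O[C@H]1C[C@@](C)(OC(C)=O)C[C@H]2CC=C(CCCNC(=O)OC(C)(C)C)[C@]21CCCO | intermediate
19 | primary amine from 18 after loss of Boc (formed in the flask) | CC(=O)O[C@H]1C[C@@](C)(OC(C)=O)C[C@H]2CC=C(CCCN)[C@]21CCCO | intermediate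
20 | 2-nitrobenzenesulfonamide of 19 | CC(=O)O[C@H]1C[C@@](C)(OC(C)=O)C[C@H]2CC=C(CCCNS(=O)(=O)c3ccccc3[N+](=O)[O-])[C@]21CCCO | intermediate
21 | N-(2-nitrophenylsulfonyl) azonane tricycle, C1=C2 double bond, 5,7-diacetate | CC(=O)O[C@H]1C[C@@](C)(OC(C)=O)C[C@H]2CC=C3CCCN(S(=O)(=O)c4ccccc4[N+](=O)[O-])CCC[C@@]321 | intermediate
22 | free azonane (secondary amine) tricycle | CC(=O)O[C@H]1C[C@@](C)(OC(C)=O)C[C@H]2CC=C3CCCNCCC[C@@]321 | intermediate
23 | N-formyl azonane tricycle with C1=C2 double bond | CC(=O)O[C@H]1C[C@@](C)(OC(C)=O)C[C@H]2CC=C3CCCN(C=O)CCC[C@@]321 | intermediate
24 | C1–C2 epoxide of 23, epoxide face not assigned, both diastereomers converge | CC(=O)O[C@H]1C[C@@](C)(OC(C)=O)C[C@H]2CC4OC43CCCN(C=O)CCC[C@@]321 | intermediate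
25 | C2 allylic alcohol with exocyclic (E)-C1=C1' double bond, C2 configuration not assigned | CC(=O)O[C@H]1C[C@@](C)(OC(C)=O)C[C@H]2CC(O)/C3=C/CCN(C=O)CCC[C@@]321 | intermediate
26 | target, (3aS,5S,7S,7aS), (E)-enone | CC(=O)O[C@H]1C[C@@](C)(OC(C)=O)C[C@H]2CC(=O)/C3=C/CCN(C=O)CCC[C@@]321 | target

## Step count and least certain steps

Total: 18 steps. Longest linear sequence: 17 steps (1 → 2 → 4 → 7 → … → 26); diene 6 is a one-step branch.

**Step 4 (key step).** The α-allyl group slows the dienophile and removes the α-hydrogen that usually helps to organise an enone on this type of catalyst. Activation may therefore be too weak, so that the acid-labile dienol ether is consumed by desilylation or by a stepwise Michael-type addition before cycloaddition, or facial discrimination may be poor.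
Fallback, from 4 and 6, returning at 7:
- The cycloaddition is run with an achiral Lewis acid (EtAlCl2, CH2Cl2, −78 °C) or under high pressure to give the racemic endo adduct F1.
- HF·pyridine in THF removes the silyl group without base, so that retro-aldol cleavage is avoided, and gives the racemic hydroxy ketone F2.
- Lipase-mediated transesterification with vinyl acetate acylates one enantiomer and should leave the (3aR,7S,7aR) alcohol F3 beside the acetate of its antipode F4. If the enzyme prefers the wanted enantiomer, its acetate is separated and hydrolysed by the same enzyme in buffer.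
- TBSOTf and 2,6-lutidine convert F3 into 7. Half of the material is lost, but the approach no longer depends on the chiral catalyst.

**Step 17.** The tertiary radical may be reduced by hydrogen-atom capture instead of losing the C1' hydrogen, the epoxide may be deoxygenated back to the alkene, or the alkene may form partly with the strained trans-in-ring geometry.
Fallback, from 23, returning at 26:
- Dihydroxylation (OsO4 cat., N-methylmorpholine N-oxide, acetone–H2O) gives the C1,C2 cis-diol F5.
- Oxidation of its secondary hydroxyl (SO3·pyridine, DMSO, i-Pr2NEt) gives the tertiary α-hydroxy ketone F6.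
- Dehydration with Burgess reagent or SOCl2/pyridine can eliminate only towards C1', since C7a is quaternary and C2 is a carbonyl, and delivers 26 directly.

**Step 13.** Intermolecular N-alkylation may compete with the slow nine-membered closure and give dimers and oligomers, and the Mitsunobu reagents cannot be diluted independently of the substrate.
Fallback, from 20, returning at 21: activation is separated from ring closure. I2, PPh3 and imidazole give the primary iodide F7, which is added by syringe pump to Cs2CO3 in MeCN at 60 °C so that the caesium sulfonamide closes the ring by SN2 displacement at a very low standing concentration.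

**Step 8.** Oxygen transfer may not stop at the allylic alkene: the homoallylic C1=C2 bond can be epoxidised as well, or the allylic alcohol can be oxidised to the enone.
Fallback, from 9, returning at 14: the order is changed so that the ring-B alkene is an electron-poor enol triflate during the epoxidation.
- HF·pyridine desilylates 9 to the hydroxy triflate F8.
- VO(acac)2 and t-BuOOH give the epoxy alcohol triflate F9.
- Coupling of F9 with alkylborane 11 under the conditions of step 6 gives 14.

**Step 2.** A palladium hydride may move the allyl double bond into conjugation, giving the propenyl dienone, and transmetalation to the hindered α-position may be slow.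
Fallback, from 2, returning at 4: the polarity is reversed.
- Ketalisation (ethylene glycol, TsOH, benzene, reflux) gives the iodo ketal F10.
- Iodine–lithium exchange (t-BuLi, THF, −78 °C) and alkylation with allyl bromide give the allyl ketal F11.
- Aqueous oxalic acid releases 4.

## Further compounds

F1 | step 4 | racemic 7a-allyl-7-(tert-butyldimethylsilyloxy)-5-methyl-2,3,3a,4,7,7a-hexahydro-1H-inden-1-one, relative configuration of 7 | CC(C)(C)[Si](C)(C)O[C@H]1C=C(C)C[C@H]2CCC(=O)[C@]21CC=C.CC(C)(C)[Si](C)(C)O[C@@H]1C=C(C)C[C@@H]2CCC(=O)[C@@]21CC=C
F2 | step 4 | racemic 7a-allyl-7-hydroxy-5-methyl-2,3,3a,4,7,7a-hexahydro-1H-inden-1-one | O[C@H]1C=C(C)C[C@H]2CCC(=O)[C@]21CC=C.O[C@@H]1C=C(C)C[C@@H]2CCC(=O)[C@@]21CC=C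
F3 | step 4 | (3aR,7S,7aR)-7a-allyl-7-hydroxy-5-methyl-2,3,3a,4,7,7a-hexahydro-1H-inden-1-one | O[C@H]1C=C(C)C[C@H]2CCC(=O)[C@]21CC=C
F4 | step 4 | (3aS,7R,7aS)-7a-allyl-5-methyl-1-oxo-2,3,3a,4,7,7a-hexahydro-1H-inden-7-yl acetate | CC(=O)O[C@@H]1C=C(C)C[C@@H]2CCC(=O)[C@@]21CC=C
F5 | step 17 | C1,C2 cis-diol of 23, face not assigned | CC(=O)O[C@H]1C[C@@](C)(OC(C)=O)C[C@H]2CC(O)C3(O)CCCN(C=O)CCC[C@@]321
F6 | step 17 | C2 ketone with tertiary C1 hydroxyl | CC(=O)O[C@H]1C[C@@](C)(OC(C)=O)C[C@H]2CC(=O)C3(O)CCCN(C=O)CCC[C@@]321
F7 | step 13 | primary iodide corresponding to 20 | CC(=O)O[C@H]1C[C@@](C)(OC(C)=O)C[C@H]2CC=C(CCCNS(=O)(=O)c3ccccc3[N+](=O)[O-])[C@]21CCCI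
F8 | step 8 | 7a-allyl-7-hydroxy-5-methyl-3a,4,7,7a-tetrahydro-3H-inden-1-yl trifluoromethanesulfonate | O[C@H]1C=C(C)C[C@H]2CC=C(OS(=O)(=O)C(F)(F)F)[C@]21CC=C
F9 | step 8 | 5,6-epoxide of F8, epoxide oxygen cis to the C7 hydroxyl | O[C@H]1[C@H]3O[C@@]3(C)C[C@H]2CC=C(OS(=O)(=O)C(F)(F)F)[C@]21CC=C
F10 | step 2 | 6-iodo-1,4-dioxaspiro[4.4]non-6-ene | IC1=CCCC12OCCO2
F11 | step 2 | 6-allyl-1,4-dioxaspiro[4.4]non-6-ene | C=CCC1=CCCC12OCCO2
A1 | alternative 1 | cyclic cis-enamide, the 2'',3''-didehydro target | CC(=O)O[C@H]1C[C@@](C)(OC(C)=O)C[C@H]2CC(=O)/C3=C/CCN(C=O)/C=C\C[C@@]321
A2 | alternative 1 | N-vinylformamide diene with the allyl group on C7a | CC(=O)O[C@H]1C[C@@](C)(OC(C)=O)C[C@H]2CC(=O)/C(=C/CCN(C=O)C=C)[C@]21CC=C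
A3 | alternative 2 | bicyclic enedione with allyl-bearing quaternary carbon | O=C1C[C@H](C)CC2=CC(=O)C[C@]21CC=C
A4 | alternative 2 | 2-allyl-5-methyl-2-(2-oxopropyl)cyclohexane-1,3-dione, allyl cis to methyl | CC(=O)C[C@@]1(CC=C)C(=O)C[C@H](C)CC1=O
A5 | alternative 3 | bicyclic cyclopentenone from the Pauson–Khand reaction | CC(C)(C)[Si](C)(C)O[C@H]1C[C@@](C)(O[Si](CC)(CC)CC)CC2=CC(=O)C[C@]21CCCOCc3ccc(OC)cc3
A6 | alternative 3 | acyclic 1,7-enyne with both silyloxy stereocentres | C#CC[C@](C)(O[Si](CC)(CC)CC)C[C@H](O[Si](C)(C)C(C)(C)C)C(=C)CCCOCc1ccc(OC)cc1
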